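## The problem

1. The target is a cis-fused decalin (ring A: C4a, C5, C6, C7, C8, C8a; ring B: C8a, C1, C2, C3, C4, C4a) with exocyclic methylenes on C2 and C7 and a quaternary gem-dimethyl carbon C4; C3 carries a two-carbon tether (C1″, C2″) to C6′ of a 1,2-dioxane whose C3′ bears an α-methyl acetic acid residue.
2. Of its six stereocentres, C3, C4a and C8a surround C4 and can be relayed from one another (C3 to C4a through enolate chemistry, C4/C4a to C8a through the faces of a locked chair), whereas C3′, C6′ and the acid α-carbon lie two methylene groups away from the decalin and cannot be controlled by it.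
3. C6′ is a fully substituted peroxide carbon whose methyl and methylene substituents are too similar for thermodynamic or simple steric control, so only a stereospecific C–O bond formation can fix it.
4. Both carbons flanking C4 are neopentyl positions, which slows every C–C bond formation there.
5. The O–O bond is at risk with phosphines, hydride reagents, low-valent metals and hydrogenation, and the acid α-hydrogen is β to a peroxide oxygen, so strong base can open the ring by elimination.
6. The two 1,1-disubstituted alkenes react with electrophiles such as mercury salts and ozone, and C3 becomes epimerisable whenever C2 is a ketone.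
7. The feature that opens the structure is ring A: C8a bears a hydrogen and is joined through the methylene C8 to C7, which carries the exocyclic alkene, so C8 can start as an exocyclic methylene on C8a of a ring B cyclohexane and C7 as the brominated carbon of a 3-bromobut-3-enyl arm on C4a.
8. Hydroboration then puts hydrogen on C8a and boron on C8, and an sp3–sp2 coupling joins C8 to C7.

## Retrosynthesis

The two exocyclic alkenes of target 44 are cut first, leading to diketo acid 43. The methylenes are removed because they would compete with the side-chain alkene for the Hg(OAc)2 that closes the peroxide and would not survive the ozonolysis used earlier; ketones are indifferent to both. 43 also lets the acid travel through the basic olefination as its carboxylate, which shields the α-centre. 43 comes from diol 42 by one oxidation and 42 from bis-silyl ether 41. The forward step must methylenate both ketones without enolising C2 towards C3 and without touching the O–O bond.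

In 41 the O2′–C6′ bond is cut, giving the (E)-alkenyl hydroperoxide 39. The neighbouring cuts (C3′–O by conjugate addition to an enoate, or by displacement from a tertiary hydroperoxide) would leave C6′ to chance. A 6-endo anti addition across a trisubstituted alkene instead translates alkene geometry into configuration: the substituent trans to C4′ ends equatorial and the cis one axial. 39 has one ring and one quaternary stereocentre fewer. The forward reaction must close through a chair with the C3′ substituent equatorial, attack the more substituted alkene carbon, and lose the metal without breaking the peroxide or reducing the C7 ketone.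

The C3′–O bond of 39 is cut next, back to mesylate 37 and alcohol 36. Displacement with inversion is chosen because the required (S)-alcohol with its syn methyl neighbour is exactly what a boron aldol reaction delivers. The forward step must favour substitution over elimination at a β-branched secondary carbon.

36 is cut at the C2″–C6′ bond into alkyl iodide 25 (used as zinc reagent 35) and vinyl iodide 34. This sp3–sp2 cut is preferred over an olefination of a C6′ methyl ketone, which gives no control of the trisubstituted alkene geometry. It places the alkene geometry and both side-chain stereocentres in a small fragment: 34 comes from pent-3-yn-1-ol 26 through (E)-iodide 28, aldehyde 29, an aldol reaction with imide 30 to 32, reduction to 33 and silylation. The coupling must retain geometry and tolerate a ketone and a free hydroxyl.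

25 is traced to chloride 24 by halide exchange and 24 to decalin 23 by cleaving the C7 methylene to the ketone. The methylene can only be parked as its ketone while it is the sole alkene in the molecule, which fixes this point in the sequence.

23 is cut at C7–C8 and at C8a–H, which opens ring A and leads to methylenecyclohexane 21 with a 3-bromobut-3-enyl arm on C4a. This cut removes a ring and a stereocentre in one operation and leaves C7 with its methylene. It asks for hydroboration from the face of C8a opposite the axial C4 methyl and for a coupling that prefers ring closure.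

21 comes from ketone 20 by methylenation (the C8 carbon). 20 comes from silyl ether 17 by shortening the allyl group to a chloroethyl chain (18, 19), and 17 from hydroxy ketone 16. The C2–O bond of 16 is cut back to enone 14, where C2 is the β-carbon; the oxygen must enter anti to the C3 substituent.

14 is cut at C4a–C5 into enone 10 and iodide 3 (from but-3-yn-1-ol 1 via 2). Alkylation of the α′-enolate is expected to give the trans isomer 12, so the cut includes an epimerisation of 12 to 14 by kinetic protonation.

10 is traced through the transposition of vinylogous ester 8, and 8 to enol carbonate 7, vinylogous ester 5 and dimedone 4. The C3–C1″ bond is the first stereogenic bond of the synthesis and is made by a catalytic asymmetric allylation. The allyl group is accepted as a two-carbon unit in disguise because this reaction class offers enantiocontrol at a neopentyl enolate carbon.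

## Roads not taken

Alternative 1: Ring B is opened by a retro-[3,3] cut of C4–C4a. The precursor is the alkoxide of 7-benzyloxy-2-(2-methylprop-1-enyl)bicyclo[2.2.2]oct-5-en-2-ol A1, and an anionic oxy-Cope rearrangement (KH, 18-crown-6) gives the cis-octalone A2. Its merit is certainty: the quaternary C4 and the cis ring fusion arise in one concerted step, with no dependence on face selectivity, and the product enolate is formed regiospecifically at C3. In this respect it is better than the chosen plan, which relies on a stereoselective hydroboration. Its weak points lie around the rearrangement. A2 has no C3 substituent, so a neopentyl enolate must be alkylated with its facial outcome unproven. C7 arrives as a benzyl ether that needs three steps to become a methylene, and the C5=C6 alkene must be hydrogenated before any other alkene is present. A1 itself needs a multistep enantioselective synthesis and carries a stereocentre (C7) made only to be destroyed. The chosen plan sets against this a conformationally locked substrate, a C3 chain and C2 oxygen in place before ring A forms, and direct delivery of the C7 methylene.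

Alternative 2: Ring A is cut at C8=C8a by a retro-aldol condensation, leading to the meso cis-4,6-bis(3-oxobutyl) derivative A3 of dimedone 4. A chiral phosphoric acid would make one arm condense with the adjacent ring carbonyl to give the bicyclic enedione A4. If it worked, this would be the shortest road: ring A, the absolute configuration and a C7 ketone (no parking step) arrive in one catalytic step, and the second arm remains as a handle. In step economy it is clearly better than the chosen plan. Four points weigh against it for this target.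
- The ring carbonyls of A3 belong to an enolisable 1,3-dione with C1H2 between them. The compound exists as a vinylogous acid whose carbonyls are poor electrophiles and are interchanged by tautomerism; desymmetrising aldolisations of this kind are established for diones that cannot enolise in this way.
- A3 is not cheap: 4 reacts with enones at C2, so both arms would have to be put on the neopentyl C4 and C6 positions with cis control.
- C8a stays sp2 in A4, and its hydrogen must be added later by an enone reduction whose cis/trans outcome is open.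
- The remaining methyl ketone arm cannot be turned into the (E)-trisubstituted alkene needed for the peroxide with geometric control.

The chosen plan answers with a ring closure that fixes C8a as it forms and with an alkene geometry set in a separate fragment.

Alternative 3: The dioxane is cut at O2′–C6′ on the complete decalin-2,7-dione. The (E)-alkenyl hydroperoxide A5 is closed 6-endo with Hg(OAc)2 (divalent mercury) and demercurated with NaBH4 to give dioxane A6. The merit is that it controls the one stereocentre nothing else controls, C6′, through alkene geometry and a chair transition state; the chosen plan uses the same stereochemical device in its own step 26. As a plan in its own right it has three weak points. It says nothing on how the cis-decalin-dione is made. It closes the peroxide with both ketones present, so C3 is epimerisable next to the C2 carbonyl throughout the hydroperoxide chemistry. Its NaBH4 demercuration threatens both ketones. The chosen plan keeps C2 as a silyl ether until the peroxide is in place, removes mercury with Bu3SnH, and supplies the decalin by the ring A closure.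

Key step: step 15

Remarks on the chemistry:
- Decalin compounds and their ring B precursors are named with the locants of the target (C1 to C8a; C1″ and C2″ for the tether; C3′ to C6′ for the dioxane).
- Assumption: the (1R,2R) ligand of step 5 is taken to deliver the (S) centre of 8; if the sense of induction is the opposite, the (1S,2S) ligand is used.

## Steps

Step 1
Reactants: 1 but-3-yn-1-ol
Product: 2 3-bromobut-3-en-1-ol
Conditions: Et4N+ HBr2− (tetraethylammonium hydrogen dibromide), CH2Cl2, 40 °C
Reagents that add atoms: hydrogen bromide (from the hydrogen dibromide salt), Br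
Why: Markovnikov hydrobromination of a terminal alkyne by the hydrogen dibromide ion stops at the 2-bromoalkene; the free hydroxyl is tolerated.

Step 2
Reactants: 2 3-bromobut-3-en-1-ol
Product: 3 2-bromo-4-iodobut-1-ene
Conditions: I2, PPh3, imidazole, CH2Cl2, 0 °C → rt
Reagents that add atoms: iodine, II
Why: Appel-type iodination of a primary alcohol through the alkoxyphosphonium salt; the vinyl bromide is inert.

Step 3
Reactants: 4 dimedone
Product: 5 3-isobutoxy-5,5-dimethylcyclohex-2-en-1-one
Conditions: i-BuOH, TsOH·H2O (cat.), toluene, reflux, Dean–Stark trap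
Reagents that add atoms: 2-methylpropan-1-ol, CC(C)CO
Why: Acid-catalysed condensation of the enolised 1,3-dione with the alcohol gives the vinylogous ester; azeotropic removal of water drives it.

Step 4
Reactants: 5 3-isobutoxy-5,5-dimethylcyclohex-2-en-1-one
Product: 7 allyl 5-isobutoxy-3,3-dimethylcyclohexa-1,5-dien-1-yl carbonate, via lithium dienolate 6 (not isolated)
Conditions: LiN(SiMe3)2, TMEDA, THF, −78 °C; allyl chloroformate, −78 → −40 °C
Reagents that add atoms: allyl chloroformate, C=CCOC(=O)Cl
Why: Kinetic α′-deprotonation gives the cross-conjugated dienolate, which the hard chloroformate acylates on oxygen (enol carbonate formation).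

Step 5
Reactants: 7 allyl 5-isobutoxy-3,3-dimethylcyclohexa-1,5-dien-1-yl carbonate
Product: 8 (6S)-6-allyl-3-isobutoxy-5,5-dimethylcyclohex-2-en-1-one
Conditions: Pd2(dba)3·CHCl3 (2.5 mol%), (1R,2R)-N,N′-bis[2-(diphenylphosphino)benzoyl]cyclohexane-1,2-diamine (5.5 mol%), toluene, 23 °C
Reagents that add atoms: none
Why: Decarboxylative asymmetric allylic alkylation (Tsuji–Trost type), a reaction class established for enol carbonates of cyclic vinylogous esters: zerovalent palladium ionises the carbonate, CO2 is lost and the enolate recombines with the π-allyl unit inside the chiral pocket. The new tertiary centre (C3 of the target) is not readily scrambled under these neutral conditions.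

Step 6
Reactants: 8 (6S)-6-allyl-3-isobutoxy-5,5-dimethylcyclohex-2-en-1-one
Product: 10 (4R)-4-allyl-5,5-dimethylcyclohex-2-en-1-one, via allylic alcohol 9 (not isolated)
Conditions: i-Bu2AlH, toluene, −78 → 0 °C; then 1 M HCl, THF, 0 °C → rt
Reagents that add atoms: water, O
Why: Stork–Danheiser transposition: 1,2-reduction of the vinylogous ester and acid hydrolysis of the resulting alkoxy allylic alcohol give the transposed enone; the stereocentre becomes the γ-carbon and is not touched.

Step 7
Reactants: 10 (4R)-4-allyl-5,5-dimethylcyclohex-2-en-1-one; 3 2-bromo-4-iodobut-1-ene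
Product: 12 (4R,6S)-4-allyl-6-(3-bromobut-3-en-1-yl)-5,5-dimethylcyclohex-2-en-1-one, via lithium dienolate 11 (not isolated)
Conditions: LiN(i-Pr)2, THF, −78 °C; then 3, DMPU, −78 → −30 °C
Reagents that add atoms: none
Why: Kinetic α′-enolate alkylation by a primary iodide, with DMPU to favour substitution over elimination. The electrophile should enter anti to the pseudoaxial C5 methyl on the face that carries only the C4 hydrogen, which places the arm trans to the allyl group.

Step 8
Reactants: 12 (4R,6S)-4-allyl-6-(3-bromobut-3-en-1-yl)-5,5-dimethylcyclohex-2-en-1-one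
Product: 14 (4R,6R)-4-allyl-6-(3-bromobut-3-en-1-yl)-5,5-dimethylcyclohex-2-en-1-one, via lithium dienolate 13 (not isolated)
Conditions: LiN(i-Pr)2, THF, −78 → −40 °C; then inverse quench into AcOH–THF, −78 °C
Reagents that add atoms: none
Why: Epimerisation by deprotonation and kinetic protonation: the proton should enter on the same open face the electrophile used in step 7, which turns the arm cis to the allyl group (the C3/C4a relationship of the target).

Step 9
Reactants: 14 (4R,6R)-4-allyl-6-(3-bromobut-3-en-1-yl)-5,5-dimethylcyclohex-2-en-1-one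
Product: 16 (2R,4S,5S)-4-allyl-2-(3-bromobut-3-en-1-yl)-5-hydroxy-3,3-dimethylcyclohexan-1-one, via pinacolboryl ketone 15 (not isolated)
Conditions: CuSO4 (2 mol%), 4-picoline (10 mol%), B2pin2 (1.2 equiv), THF–H2O, rt; then NaBO3·4H2O, rt
Reagents that add atoms: sodium perborate tetrahydrate, [Na+].OO[B-](O)(O)O (the hydroxyl oxygen); bis(pinacolato)diboron, CC1(C)OB(OC1(C)C)B1OC(C)(C)C(C)(C)O1 (the boron of 15 only)
Why: Copper-catalysed conjugate borylation of the enone followed by oxidation with retention; the boryl group should add anti to the adjacent allyl group, giving the trans hydroxyl. The near-neutral medium and the enolate formed on the other side of the carbonyl leave the α-stereocentre alone.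

Step 10
Reactants: 16 (2R,4S,5S)-4-allyl-2-(3-bromobut-3-en-1-yl)-5-hydroxy-3,3-dimethylcyclohexan-1-one
Product: 17 (2R,4S,5S)-4-allyl-2-(3-bromobut-3-en-1-yl)-5-[(tert-butyldimethylsilyl)oxy]-3,3-dimethylcyclohexan-1-one
Conditions: TBSOTf, 2,6-lutidine, CH2Cl2, −78 → 0 °C
Reagents that add atoms: tert-butyldimethylsilyl triflate, CC(C)(C)[Si](C)(C)OS(=O)(=O)C(F)(F)F
Why: Silylation of a hindered secondary alcohol with the silyl triflate; the weak base does not trigger β-elimination of the aldol-type product.

Step 11
Reactants: 17 (2R,4S,5S)-4-allyl-2-(3-bromobut-3-en-1-yl)-5-[(tert-butyldimethylsilyl)oxy]-3,3-dimethylcyclohexan-1-one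
Product: 18 (2R,4S,5S)-2-(3-bromobut-3-en-1-yl)-5-[(tert-butyldimethylsilyl)oxy]-3,3-dimethyl-4-(2-oxoethyl)cyclohexan-1-one
Conditions: OsO4 (2 mol%), NaIO4 (4 equiv), 2,6-lutidine, 1,4-dioxane–H2O (3:1), rt
Reagents that add atoms: osmium tetroxide, O=[Os](=O)(=O)=O (catalytic carrier of the oxygen); sodium periodate, [Na+].[O-]I(=O)(=O)=O
Why: Lemieux–Johnson cleavage: the monosubstituted alkene is dihydroxylated much faster than the electron-poor 2-bromoalkene, and periodate cleaves the diol to the aldehyde.

Step 12
Reactants: 18 (2R,4S,5S)-2-(3-bromobut-3-en-1-yl)-5-[(tert-butyldimethylsilyl)oxy]-3,3-dimethyl-4-(2-oxoethyl)cyclohexan-1-one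
Product: 19 (2R,4S,5S)-2-(3-bromobut-3-en-1-yl)-5-[(tert-butyldimethylsilyl)oxy]-4-(2-hydroxyethyl)-3,3-dimethylcyclohexan-1-one
Conditions: NaBH4, MeOH–CH2Cl2, −78 °C
Reagents that add atoms: none
Why: Chemoselective borohydride reduction: at low temperature the aldehyde is reduced far faster than the hindered α-branched ketone.

Step 13
Reactants: 19 (2R,4S,5S)-2-(3-bromobut-3-en-1-yl)-5-[(tert-butyldimethylsilyl)oxy]-4-(2-hydroxyethyl)-3,3-dimethylcyclohexan-1-one
Product: 20 (2R,4S,5S)-2-(3-bromobut-3-en-1-yl)-5-[(tert-butyldimethylsilyl)oxy]-4-(2-chloroethyl)-3,3-dimethylcyclohexan-1-one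
Conditions: PPh3, CCl4, CH2Cl2, 0 °C → rt
Reagents that add atoms: carbon tetrachloride, ClC(Cl)(Cl)Cl
Why: Appel chlorination of the primary alcohol; the chloride is chosen as a placeholder that is inert to boranes, palladium and ozone and can later be exchanged for iodide.

Step 14
Reactants: 20 (2R,4S,5S)-2-(3-bromobut-3-en-1-yl)-5-[(tert-butyldimethylsilyl)oxy]-4-(2-chloroethyl)-3,3-dimethylcyclohexan-1-one
Product: 21 tert-butyl{[(1S,2S,4S)-4-(3-bromobut-3-en-1-yl)-2-(2-chloroethyl)-3,3-dimethyl-5-methylidenecyclohexyl]oxy}dimethylsilane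
Conditions: Tebbe reagent Cp2Ti(μ-Cl)(μ-CH2)AlMe2, pyridine (cat.), THF–toluene, −40 °C → rt
Reagents that add atoms: Tebbe reagent Cp2Ti(μ-Cl)(μ-CH2)AlMe2 (drawn with the chloride on titanium only), C[Al](C)C[Ti](Cl)(C1C=CC=C1)C1C=CC=C1
Why: Tebbe methylenation: the reagent releases the titanium methylidene Cp2Ti=CH2, which adds to the carbonyl to give an oxatitanacyclobutane that fragments to the alkene. The reagent is non-basic, so the α-stereocentre and the β-silyloxy group of this hindered ketone should survive.

Step 15
Reactants: 21 tert-butyl{[(1S,2S,4S)-4-(3-bromobut-3-en-1-yl)-2-(2-chloroethyl)-3,3-dimethyl-5-methylidenecyclohexyl]oxy}dimethylsilane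
Product: 23 tert-butyl{[(2S,3S,4aS,8aS)-3-(2-chloroethyl)-4,4-dimethyl-7-methylidenedecahydronaphthalen-2-yl]oxy}dimethylsilane, via B-alkyl-9-BBN 22 (not isolated)
Conditions: 9-BBN (1.5 equiv), THF, 0 → 45 °C; then 3 M aq. K3PO4, Pd(dppf)Cl2 (10 mol%), AsPh3 (10 mol%), DMF–THF, 60 °C, 0.01 M
Reagents that add atoms: none
Why: 9-BBN adds across the exocyclic C8a=C8 bond through the four-centre syn transition state, boron on the terminal carbon C8 and hydrogen on C8a; zerovalent palladium then inserts into the C7–Br bond, the primary alkyl group is transferred from the base-activated borane, and reductive elimination forms C7–C8. The closest known reaction type is 9-BBN hydroboration of a diene carrying a 2-bromoalkene followed by intramolecular B-alkyl Suzuki–Miyaura coupling to a methylenecycloalkane. Ring A closes as a six-membered ring by sp3–sp2 reductive elimination from a seven-membered palladacycle, and the C7 alkene stays exocyclic. The new stereocentre C8a is set in the hydroboration: 21 is locked in the chair with the C2 silyloxy group, the C3 chain and the C4a arm all equatorial, so one C4 methyl is axial and 1,3 to C8a on the axial face. The bulky borane should therefore deliver hydrogen from the equatorial side, which leaves C8 axial and cis to the arm and gives the cis ring fusion. The step needs chemoselectivity between the 1,1-dialkyl alkene and the 2-bromoalkene, which the low reactivity of halogen-bearing alkenes towards 9-BBN should secure; the alkyl chloride and silyl ether are inert in both stages. High dilution favours ring closure over intermolecular coupling, and the wide-bite-angle dppf ligand favours reductive elimination over β-hydride loss.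

Step 16
Reactants: 23 tert-butyl{[(2S,3S,4aS,8aS)-3-(2-chloroethyl)-4,4-dimethyl-7-methylidenedecahydronaphthalen-2-yl]oxy}dimethylsilane
Product: 24 (2S,3S,4aS,8aR)-2-[(tert-butyldimethylsilyl)oxy]-3-(2-chloroethyl)-4,4-dimethyldecahydronaphthalen-7-one
Conditions: O3, CH2Cl2–MeOH, −78 °C; then Me2S, −78 °C → rt
Reagents that add atoms: ozone, [O-][O+]=O
Why: Ozonolysis of the only alkene parks C7 as a ketone, which will pass the mercury-mediated peroxide closure untouched.

Step 17
Reactants: 24 (2S,3S,4aS,8aR)-2-[(tert-butyldimethylsilyl)oxy]-3-(2-chloroethyl)-4,4-dimethyldecahydronaphthalen-7-one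
Product: 25 (2S,3S,4aS,8aR)-2-[(tert-butyldimethylsilyl)oxy]-3-(2-iodoethyl)-4,4-dimethyldecahydronaphthalen-7-one
Conditions: NaI, acetone, reflux
Reagents that add atoms: sodium iodide, [Na+].[I-]
Why: Finkelstein exchange at the primary carbon, driven by precipitation of sodium chloride.

Step 18
Reactants: 26 pent-3-yn-1-ol
Product: 28 (3E)-4-iodopent-3-en-1-ol, via alkenylzirconocene 27 (not isolated)
Conditions: Cp2Zr(H)Cl (2.6 equiv), THF, 25 → 40 °C; then I2, THF, 0 °C
Reagents that add atoms: iodine, II
Why: Syn hydrozirconation of the internal alkyne; with excess hydride the zirconium settles on the less hindered, methyl-bearing carbon, and iodinolysis with retention gives the (E)-vinyl iodide. The first equivalent is consumed by the hydroxyl.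

Step 19
Reactants: 28 (3E)-4-iodopent-3-en-1-ol
Product: 29 (3E)-4-iodopent-3-enal
Conditions: Dess–Martin periodinane, NaHCO3, CH2Cl2, 0 °C; used without chromatography
Reagents that add atoms: none
Why: Dess–Martin oxidation under buffered, neutral conditions avoids migration of the β,γ-alkene into conjugation.

Step 20
Reactants: 30 (4R)-4-benzyl-3-propanoyl-1,3-oxazolidin-2-one; 29 (3E)-4-iodopent-3-enal
Product: 32 (4R)-4-benzyl-3-[(2R,3S,5E)-3-hydroxy-6-iodo-2-methylhept-5-enoyl]-1,3-oxazolidin-2-one, via dibutylboron enolate 31 (not isolated)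
Conditions: Bu2BOTf, Et3N, CH2Cl2, −78 → 0 °C; 29, −78 → 0 °C; then pH 7 buffer, MeOH, 30% H2O2, 0 °C
Reagents that add atoms: none
Why: Evans syn-aldol reaction: the (Z)-boron enolate reacts through a closed chair transition state and the auxiliary selects the enolate face, setting the α-methyl centre and the carbinol centre syn. The carbinol is formed with the configuration opposite to that needed at C3′, as required for the later inversion.

Step 21
Reactants: 32 (4R)-4-benzyl-3-[(2R,3S,5E)-3-hydroxy-6-iodo-2-methylhept-5-enoyl]-1,3-oxazolidin-2-one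
Product: 33 (2S,3S,5E)-6-iodo-2-methylhept-5-ene-1,3-diol
Conditions: LiBH4, MeOH (1 equiv), THF, 0 °C
Reagents that add atoms: none
Why: Reductive removal of the auxiliary gives the primary alcohol without touching the vinyl iodide or the α-centre.

Step 22
Reactants: 33 (2S,3S,5E)-6-iodo-2-methylhept-5-ene-1,3-diol
Product: 34 (2S,3S,5E)-1-[(tert-butyldimethylsilyl)oxy]-6-iodo-2-methylhept-5-en-3-ol
Conditions: TBSCl (1.05 equiv), imidazole, CH2Cl2, −20 → 0 °C
Reagents that add atoms: tert-butyldimethylsilyl chloride, CC(C)(C)[Si](C)(C)Cl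
Why: Selective silylation of the primary hydroxyl over the hindered secondary one.

Step 23
Reactants: 25 (2S,3S,4aS,8aR)-2-[(tert-butyldimethylsilyl)oxy]-3-(2-iodoethyl)-4,4-dimethyldecahydronaphthalen-7-one; 34 (2S,3S,5E)-1-[(tert-butyldimethylsilyl)oxy]-6-iodo-2-methylhept-5-en-3-ol
Product: 36 (2S,3S,4aS,8aR)-2-[(tert-butyldimethylsilyl)oxy]-3-[(3E,6S,7S)-8-[(tert-butyldimethylsilyl)oxy]-6-hydroxy-3,7-dimethyloct-3-en-1-yl]-4,4-dimethyldecahydronaphthalen-7-one, via alkylzinc iodide 35 (not isolated)
Conditions: Zn dust (activated with BrCH2CH2Br and Me3SiCl), LiCl, THF, 40 °C; then 34 (1.2 equiv), Pd(OAc)2 (3 mol%), SPhos (6 mol%), THF, 25 °C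
Reagents that add atoms: none
Why: Zinc insertion into the primary iodide tolerates the ketone and silyl ethers, and the Negishi sp3–sp2 coupling retains the (E) geometry. With this catalyst, coupling is known to outpace protonation of the organozinc by a free hydroxyl.

Step 24
Reactants: 36 (2S,3S,4aS,8aR)-2-[(tert-butyldimethylsilyl)oxy]-3-[(3E,6S,7S)-8-[(tert-butyldimethylsilyl)oxy]-6-hydroxy-3,7-dimethyloct-3-en-1-yl]-4,4-dimethyldecahydronaphthalen-7-one
Product: 37 (3E,6S,7S)-8-[(tert-butyldimethylsilyl)oxy]-1-[(2S,3S,4aS,8aR)-2-[(tert-butyldimethylsilyl)oxy]-4,4-dimethyl-7-oxodecahydronaphthalen-3-yl]-3,7-dimethyloct-3-en-6-yl methanesulfonate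
Conditions: MsCl, Et3N, CH2Cl2, 0 °C
Reagents that add atoms: methanesulfonyl chloride, CS(=O)(=O)Cl
Why: Sulfonylation of the secondary alcohol with retention, which prepares C3′ for displacement.

Step 25
Reactants: 37 (3E,6S,7S)-8-[(tert-butyldimethylsilyl)oxy]-1-[(2S,3S,4aS,8aR)-2-[(tert-butyldimethylsilyl)oxy]-4,4-dimethyl-7-oxodecahydronaphthalen-3-yl]-3,7-dimethyloct-3-en-6-yl methanesulfonate
Product: 39 (2S,3S,4aS,8aR)-2-[(tert-butyldimethylsilyl)oxy]-3-[(3E,6R,7S)-8-[(tert-butyldimethylsilyl)oxy]-6-hydroperoxy-3,7-dimethyloct-3-en-1-yl]-4,4-dimethyldecahydronaphthalen-7-one, via peroxyketal 38 (not isolated)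
Conditions: 2-methoxyprop-2-yl hydroperoxide, CsOH·H2O, DMF, 0 °C → rt; then AcOH–H2O–THF, rt
Reagents that add atoms: 2-methoxyprop-2-yl hydroperoxide, COC(C)(C)OO
Why: SN2 displacement of the secondary mesylate by the caesium salt of a monoprotected hydrogen peroxide inverts C3′ to the (R) configuration of the target; mild acid then frees the hydroperoxide from the peroxyketal.

Step 26
Reactants: 39 (2S,3S,4aS,8aR)-2-[(tert-butyldimethylsilyl)oxy]-3-[(3E,6R,7S)-8-[(tert-butyldimethylsilyl)oxy]-6-hydroperoxy-3,7-dimethyloct-3-en-1-yl]-4,4-dimethyldecahydronaphthalen-7-one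
Product: 41 (2S,3S,4aS,8aR)-2-[(tert-butyldimethylsilyl)oxy]-3-{2-[(3′R,6′S)-3′-{(2S)-1-[(tert-butyldimethylsilyl)oxy]propan-2-yl}-6′-methyl-1,2-dioxan-6′-yl]ethyl}-4,4-dimethyldecahydronaphthalen-7-one, via organomercury acetate 40 (not isolated)
Conditions: Hg(OAc)2 (1.1 equiv), CH2Cl2, 0 °C; then Bu3SnH (2 equiv), THF, 0 °C → rt
Reagents that add atoms: none
Why: Cycloperoxymercuration: the hydroperoxide oxygen attacks the more substituted carbon C6′ of the mercurinium ion anti to mercury in a 6-endo chair with the C3′ substituent equatorial. The (E) geometry therefore places the tether equatorial and the methyl axial, which is the (6′S) configuration. The ring-bound mercury is then replaced by hydrogen with Bu3SnH, which spares the ketone; a ring radical is poorly aligned for O–O scission.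

Step 27
Reactants: 41 (2S,3S,4aS,8aR)-2-[(tert-butyldimethylsilyl)oxy]-3-{2-[(3′R,6′S)-3′-{(2S)-1-[(tert-butyldimethylsilyl)oxy]propan-2-yl}-6′-methyl-1,2-dioxan-6′-yl]ethyl}-4,4-dimethyldecahydronaphthalen-7-one
Product: 42 (2S,3S,4aS,8aR)-2-hydroxy-3-{2-[(3′R,6′S)-3′-[(2S)-1-hydroxypropan-2-yl]-6′-methyl-1,2-dioxan-6′-yl]ethyl}-4,4-dimethyldecahydronaphthalen-7-one
Conditions: HF (48% aq.), MeCN–THF, 0 °C → rt
Reagents that add atoms: none
Why: Acidic fluoride cleaves both silyl ethers; the dialkyl peroxide and the ketone are inert to these conditions.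

Step 28
Reactants: 42 (2S,3S,4aS,8aR)-2-hydroxy-3-{2-[(3′R,6′S)-3′-[(2S)-1-hydroxypropan-2-yl]-6′-methyl-1,2-dioxan-6′-yl]ethyl}-4,4-dimethyldecahydronaphthalen-7-one
Product: 43 (2R)-2-[(3R,6S)-6-{2-[(3S,4aS,8aS)-4,4-dimethyl-2,7-dioxodecahydronaphthalen-3-yl]ethyl}-6-methyl-1,2-dioxan-3-yl]propanoic acid
Conditions: CrO3, H2SO4, H2O, acetone, 0 °C
Reagents that add atoms: water, O
Why: Jones oxidation takes the secondary alcohol to the C2 ketone and the primary alcohol through its aldehyde hydrate to the acid in one operation. Dialkyl peroxides withstand hexavalent chromium, and the acidic medium avoids base-induced opening of the β-peroxy carbonyl unit.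

Step 29
Reactants: 43 (2R)-2-[(3R,6S)-6-{2-[(3S,4aS,8aS)-4,4-dimethyl-2,7-dioxodecahydronaphthalen-3-yl]ethyl}-6-methyl-1,2-dioxan-3-yl]propanoic acid
Product: 44 (2R)-2-[(3R,6S)-6-{2-[(3R,4aS,8aS)-4,4-dimethyl-2,7-dimethylidenedecahydronaphthalen-3-yl]ethyl}-6-methyl-1,2-dioxan-3-yl]propanoic acid
Conditions: Ph3PCH3Br (6 equiv), KOt-Bu (5.8 equiv), THF, 0 °C; then 43, 0 °C → rt; aqueous acid work-up
Reagents that add atoms: methyltriphenylphosphonium bromide, C[P+](c1ccccc1)(c1ccccc1)c1ccccc1.[Br-]
Why: Double Wittig methylenation: the acid is first converted to its carboxylate, which is inert and keeps the α-hydrogen from being removed, and both ketones are then olefinated. Dialkyl peroxides tolerate phosphorus ylides at or below room temperature.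

## Compound list

1 | but-3-yn-1-ol | C#CCCO | starting material
2 | 3-bromobut-3-en-1-ol | C=C(Br)CCO | intermediate
3 | 2-bromo-4-iodobut-1-ene | C=C(Br)CCI | intermediate
4 | dimedone (5,5-dimethylcyclohexane-1,3-dione) | CC1(C)CC(=O)CC(=O)C1 | starting material
5 | 3-isobutoxy-5,5-dimethylcyclohex-2-en-1-one | O=C1C=C(OCC(C)C)CC(C)(C)C1 | intermediate
6 | lithium 5-isobutoxy-3,3-dimethylcyclohexa-1,5-dien-1-olate (not isolated) | [Li]OC1=CC(C)(C)CC(OCC(C)C)=C1 | intermediate
7 | allyl 5-isobutoxy-3,3-dimethylcyclohexa-1,5-dien-1-yl carbonate | C=CCOC(=O)OC1=CC(C)(C)CC(OCC(C)C)=C1 | intermediate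
8 | (6S)-6-allyl-3-isobutoxy-5,5-dimethylcyclohex-2-en-1-one | O=C1C=C(OCC(C)C)CC(C)(C)[C@@H]1CC=C | intermediate
9 | (6S)-6-allyl-3-isobutoxy-5,5-dimethylcyclohex-2-en-1-ol, both C1 epimers (not isolated) | OC1C=C(OCC(C)C)CC(C)(C)[C@@H]1CC=C | intermediate
10 | (4R)-4-allyl-5,5-dimethylcyclohex-2-en-1-one | O=C1C=C[C@@H](CC=C)C(C)(C)C1 | intermediate
11 | lithium (4R)-4-allyl-3,3-dimethylcyclohexa-1,5-dien-1-olate (not isolated) | [Li]OC1=CC(C)(C)[C@H](CC=C)C=C1 | intermediate
12 | (4R,6S)-4-allyl-6-(3-bromobut-3-en-1-yl)-5,5-dimethylcyclohex-2-en-1-one (allyl and bromobutenyl trans) | O=C1C=C[C@@H](CC=C)C(C)(C)[C@@H]1CCC(Br)=C | intermediate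
13 | lithium (4R)-4-allyl-2-(3-bromobut-3-en-1-yl)-3,3-dimethylcyclohexa-1,5-dien-1-olate (not isolated) | [Li]OC1=C(CCC(Br)=C)C(C)(C)[C@H](CC=C)C=C1 | intermediate
14 | (4R,6R)-4-allyl-6-(3-bromobut-3-en-1-yl)-5,5-dimethylcyclohex-2-en-1-one (allyl and bromobutenyl cis) | O=C1C=C[C@@H](CC=C)C(C)(C)[C@H]1CCC(Br)=C | intermediate
15 | (2R,4R,5S)-4-allyl-2-(3-bromobut-3-en-1-yl)-3,3-dimethyl-5-(4,4,5,5-tetramethyl-1,3,2-dioxaborolan-2-yl)cyclohexan-1-one (not isolated) | O=C1C[C@H](B2OC(C)(C)C(C)(C)O2)[C@@H](CC=C)C(C)(C)[C@H]1CCC(Br)=C | intermediate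
16 | (2R,4S,5S)-4-allyl-2-(3-bromobut-3-en-1-yl)-5-hydroxy-3,3-dimethylcyclohexan-1-one | O=C1C[C@H](O)[C@@H](CC=C)C(C)(C)[C@H]1CCC(Br)=C | intermediate
17 | (2R,4S,5S)-4-allyl-2-(3-bromobut-3-en-1-yl)-5-[(tert-butyldimethylsilyl)oxy]-3,3-dimethylcyclohexan-1-one | O=C1C[C@H](O[Si](C)(C)C(C)(C)C)[C@@H](CC=C)C(C)(C)[C@H]1CCC(Br)=C | intermediate
18 | (2R,4S,5S)-2-(3-bromobut-3-en-1-yl)-5-[(tert-butyldimethylsilyl)oxy]-3,3-dimethyl-4-(2-oxoethyl)cyclohexan-1-one | O=C1C[C@H](O[Si](C)(C)C(C)(C)C)[C@@H](CC=O)C(C)(C)[C@H]1CCC(Br)=C | intermediate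
19 | (2R,4S,5S)-2-(3-bromobut-3-en-1-yl)-5-[(tert-butyldimethylsilyl)oxy]-4-(2-hydroxyethyl)-3,3-dimethylcyclohexan-1-one | O=C1C[C@H](O[Si](C)(C)C(C)(C)C)[C@@H](CCO)C(C)(C)[C@H]1CCC(Br)=C | intermediate
20 | (2R,4S,5S)-2-(3-bromobut-3-en-1-yl)-5-[(tert-butyldimethylsilyl)oxy]-4-(2-chloroethyl)-3,3-dimethylcyclohexan-1-one | O=C1C[C@H](O[Si](C)(C)C(C)(C)C)[C@@H](CCCl)C(C)(C)[C@H]1CCC(Br)=C | intermediate
21 | tert-butyl{[(1S,2S,4S)-4-(3-bromobut-3-en-1-yl)-2-(2-chloroethyl)-3,3-dimethyl-5-methylidenecyclohexyl]oxy}dimethylsilane (key-step precursor; silyloxy, chain and arm all equatorial) | C=C1C[C@H](O[Si](C)(C)C(C)(C)C)[C@@H](CCCl)C(C)(C)[C@H]1CCC(Br)=C | intermediate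
22 | 9-{[(1S,2S,4S,5S)-2-(3-bromobut-3-en-1-yl)-5-[(tert-butyldimethylsilyl)oxy]-4-(2-chloroethyl)-3,3-dimethylcyclohexyl]methyl}-9-borabicyclo[3.3.1]nonane (not isolated) | C(B1C2CCCC1CCC2)[C@H]1C[C@H](O[Si](C)(C)C(C)(C)C)[C@@H](CCCl)C(C)(C)[C@H]1CCC(Br)=C | intermediate
23 | tert-butyl{[(2S,3S,4aS,8aS)-3-(2-chloroethyl)-4,4-dimethyl-7-methylidenedecahydronaphthalen-2-yl]oxy}dimethylsilane (cis-decalin; key-step product) | C=C1CC[C@H]2[C@@H](C1)C[C@H](O[Si](C)(C)C(C)(C)C)[C@@H](CCCl)C2(C)C | intermediate
24 | (2S,3S,4aS,8aR)-2-[(tert-butyldimethylsilyl)oxy]-3-(2-chloroethyl)-4,4-dimethyldecahydronaphthalen-7-one | O=C1CC[C@H]2[C@@H](C1)C[C@H](O[Si](C)(C)C(C)(C)C)[C@@H](CCCl)C2(C)C | intermediate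
25 | (2S,3S,4aS,8aR)-2-[(tert-butyldimethylsilyl)oxy]-3-(2-iodoethyl)-4,4-dimethyldecahydronaphthalen-7-one | O=C1CC[C@H]2[C@@H](C1)C[C@H](O[Si](C)(C)C(C)(C)C)[C@@H](CCI)C2(C)C | intermediate
26 | pent-3-yn-1-ol | CC#CCCO | starting material
27 | (E)-alkenylzirconocene chloride from 26, zirconium on C4 and on oxygen (not isolated) | Cl[Zr](C1C=CC=C1)(C1C=CC=C1)/C(C)=C/CCO[Zr](Cl)(C1C=CC=C1)C1C=CC=C1 | intermediate
28 | (3E)-4-iodopent-3-en-1-ol | I/C(C)=C/CCO | intermediate
29 | (3E)-4-iodopent-3-enal | I/C(C)=C/CC=O | intermediate
30 | (4R)-4-benzyl-3-propanoyl-1,3-oxazolidin-2-one | CCC(=O)N1[C@H](Cc2ccccc2)COC1=O | starting material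
31 | dibutylboron (Z)-enolate of 30 (not isolated) | C/C=C(\OB(CCCC)CCCC)N1[C@H](Cc2ccccc2)COC1=O | intermediate
32 | (4R)-4-benzyl-3-[(2R,3S,5E)-3-hydroxy-6-iodo-2-methylhept-5-enoyl]-1,3-oxazolidin-2-one | I/C(C)=C/C[C@H](O)[C@@H](C)C(=O)N1[C@H](Cc2ccccc2)COC1=O | intermediate
33 | (2S,3S,5E)-6-iodo-2-methylhept-5-ene-1,3-diol | I/C(C)=C/C[C@H](O)[C@@H](C)CO | intermediate
34 | (2S,3S,5E)-1-[(tert-butyldimethylsilyl)oxy]-6-iodo-2-methylhept-5-en-3-ol | I/C(C)=C/C[C@H](O)[C@@H](C)CO[Si](C)(C)C(C)(C)C | intermediate
35 | alkylzinc iodide from 25: {2-[(2S,3S,4aS,8aR)-2-[(tert-butyldimethylsilyl)oxy]-4,4-dimethyl-7-oxodecahydronaphthalen-3-yl]ethyl}zinc iodide (not isolated) | O=C1CC[C@H]2[C@@H](C1)C[C@H](O[Si](C)(C)C(C)(C)C)[C@@H](CC[Zn]I)C2(C)C | intermediate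
36 | (2S,3S,4aS,8aR)-2-[(tert-butyldimethylsilyl)oxy]-3-[(3E,6S,7S)-8-[(tert-butyldimethylsilyl)oxy]-6-hydroxy-3,7-dimethyloct-3-en-1-yl]-4,4-dimethyldecahydronaphthalen-7-one | O=C1CC[C@H]2[C@@H](C1)C[C@H](O[Si](C)(C)C(C)(C)C)[C@@H](CC/C(C)=C/C[C@H](O)[C@@H](C)CO[Si](C)(C)C(C)(C)C)C2(C)C | intermediate
37 | (6S,7S)-methanesulfonate of 36 | O=C1CC[C@H]2[C@@H](C1)C[C@H](O[Si](C)(C)C(C)(C)C)[C@@H](CC/C(C)=C/C[C@H](OS(C)(=O)=O)[C@@H](C)CO[Si](C)(C)C(C)(C)C)C2(C)C | intermediate
38 | (6R,7S)-6-[(2-methoxypropan-2-yl)peroxy] analogue of 36 (not isolated) | O=C1CC[C@H]2[C@@H](C1)C[C@H](O[Si](C)(C)C(C)(C)C)[C@@H](CC/C(C)=C/C[C@@H](OOC(C)(C)OC)[C@@H](C)CO[Si](C)(C)C(C)(C)C)C2(C)C | intermediate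
39 | (2S,3S,4aS,8aR)-2-[(tert-butyldimethylsilyl)oxy]-3-[(3E,6R,7S)-8-[(tert-butyldimethylsilyl)oxy]-6-hydroperoxy-3,7-dimethyloct-3-en-1-yl]-4,4-dimethyldecahydronaphthalen-7-one | O=C1CC[C@H]2[C@@H](C1)C[C@H](O[Si](C)(C)C(C)(C)C)[C@@H](CC/C(C)=C/C[C@@H](OO)[C@@H](C)CO[Si](C)(C)C(C)(C)C)C2(C)C | intermediate
40 | (3′R,5′R,6′S)-5′-(acetoxymercurio) derivative of 41, mercury equatorial on C5′ (not isolated) | O=C1CC[C@H]2[C@@H](C1)C[C@H](O[Si](C)(C)C(C)(C)C)[C@@H](CC[C@@]3(C)[C@H]([Hg]OC(C)=O)C[C@H]([C@@H](C)CO[Si](C)(C)C(C)(C)C)OO3)C2(C)C | intermediate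
41 | (2S,3S,4aS,8aR)-2-[(tert-butyldimethylsilyl)oxy]-3-{2-[(3′R,6′S)-3′-{(2S)-1-[(tert-butyldimethylsilyl)oxy]propan-2-yl}-6′-methyl-1,2-dioxan-6′-yl]ethyl}-4,4-dimethyldecahydronaphthalen-7-one | O=C1CC[C@H]2[C@@H](C1)C[C@H](O[Si](C)(C)C(C)(C)C)[C@@H](CC[C@@]3(C)CC[C@H]([C@@H](C)CO[Si](C)(C)C(C)(C)C)OO3)C2(C)C | intermediate
42 | (2S,3S,4aS,8aR)-2-hydroxy-3-{2-[(3′R,6′S)-3′-[(2S)-1-hydroxypropan-2-yl]-6′-methyl-1,2-dioxan-6′-yl]ethyl}-4,4-dimethyldecahydronaphthalen-7-one | O=C1CC[C@H]2[C@@H](C1)C[C@H](O)[C@@H](CC[C@@]3(C)CC[C@H]([C@@H](C)CO)OO3)C2(C)C | intermediate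
43 | (2R)-2-[(3R,6S)-6-{2-[(3S,4aS,8aS)-4,4-dimethyl-2,7-dioxodecahydronaphthalen-3-yl]ethyl}-6-methyl-1,2-dioxan-3-yl]propanoic acid | O=C1CC[C@H]2[C@@H](C1)CC(=O)[C@@H](CC[C@@]3(C)CC[C@H]([C@@H](C)C(=O)O)OO3)C2(C)C | intermediate
44 | (2R)-2-[(3R,6S)-6-{2-[(3R,4aS,8aS)-4,4-dimethyl-2,7-dimethylidenedecahydronaphthalen-3-yl]ethyl}-6-methyl-1,2-dioxan-3-yl]propanoic acid (CNP0363961.1) | C=C1CC[C@H]2[C@@H](C1)CC(=C)[C@@H](CC[C@@]1(C)CC[C@H]([C@@H](C)C(=O)O)OO1)C2(C)C | target

## Step count and least certain steps

Total step count: 29. Longest linear sequence: 22 steps, from dimedone 4 to target 44 (steps 3 to 17 and 23 to 29); the arm reagent (steps 1 and 2) and the side-chain fragment (steps 18 to 22) are made in parallel.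

Step 15 (key step). The most likely failure is incomplete face discrimination in the hydroboration, with some hydrogen delivered to the axial face of C8a so that a trans-fused product accompanies 23. The second is slow transmetallation of the hindered, β-branched alkylborane, which would let protodeboronation and intermolecular coupling compete with ring closure. Fallback: from 21, the same hydroboration is followed by oxidation with NaBO3 to the primary alcohol F1, at which stage any C8a epimer can be removed by chromatography. Iodination (I2, PPh3, imidazole) gives the primary iodide F2. Zinc then inserts into the C–I bond only (Zn, LiCl, THF), and an intramolecular Negishi coupling with Pd(dppf)Cl2 joins C8 to C7, returning to the route at 23.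

Step 5. The enantioselectivity may be eroded: the enolate carbon is neopentyl, so recombination with the allyl unit may occur partly outside the chiral pocket, and proton transfer between product and enolate can scramble the new tertiary centre. Fallback: the material is carried on to 16 and the unwanted enantiomer is removed there by enzymatic kinetic resolution. From 16 of insufficient enantiomeric purity, Candida antarctica lipase B and vinyl acetate in tert-butyl methyl ether should acetylate the enantiomer with the (R)-carbinol, following the empirical rule for lipase acylation of secondary alcohols. This gives the acetate of ent-16 F3, which is separated by chromatography; the unreacted alcohol re-enters the route at 16.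

Step 8. The proton is a small electrophile, so facial control in the kinetic protonation may be incomplete. Deprotonation of the hindered methine may also be slow or may occur at the γ-position, which would deconjugate the enone. Fallback: thermodynamic control at a later, saturated stage. From 12, the conditions of steps 9 and 10 give the C2-epimeric hydroxy ketone F4 and its silyl ether F5. DBU in toluene at room temperature, mild enough to leave the poorly leaving β-silyloxy group in place, then equilibrates the centre next to the ketone towards the all-equatorial isomer, which is 17. It is separated and the remainder is resubmitted, rejoining the route at 17.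

Step 25. Elimination of the β-branched secondary mesylate by the basic peroxide anion may outrun substitution, and this would consume advanced material. Fallback: the C–O bond is made on the small fragment before the coupling, where excess nucleophile and losses are affordable. From 34, mesylation gives the fragment mesylate F6, and displacement with the caesium salt of 2-methoxyprop-2-yl hydroperoxide gives the fragment peroxyketal F7 with inversion. Negishi coupling of F7 with the zinc reagent 35 under the conditions of step 23 returns to the route at 38; peroxyketals of this kind pass palladium-catalysed Stille and Sonogashira couplings, which speaks for their survival here.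

Step 26. The ring closure may pass in part through a chair with the C3′ substituent axial or through a boat, giving the C6′ epimer. The radical demercuration may also cleave the O–O bond. Fallback: the peroxide is built in the opposite order, without mercury. From 37, Mukaiyama–Isayama hydroperoxysilylation of the trisubstituted alkene (Co(thd)2, thd = 2,2,6,6-tetramethylheptane-3,5-dionate, O2, Et3SiH) places a triethylsilyl peroxide on C6′, giving the silyl peroxide F8 as both C6′ epimers. One equivalent of Bu4NF at low temperature, under which the Si–O–O bond should be cleaved faster than the silyl ethers, frees the peroxide anion. This displaces the mesylate intramolecularly with inversion at C3′ to give 41 together with its C6′ epimer F9. Chromatography removes F9 and the route is rejoined at 41, at the cost of half the material.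

Step 29. The basic ylide may enolise the C2 ketone towards C3 and epimerise that centre, may attack the O–O bond, or may fail to reach the hindered C2 carbonyl. Fallback: a Peterson olefination through a weakly basic organocerium reagent. From 43, Me3SiCH2Li with CeCl3 in THF at −78 °C adds to both ketones (one further equivalent is consumed by the acid) to give the bis(β-hydroxysilane) acid F10. Aqueous HF in MeCN then induces elimination of both silanol units and gives 44.

## Further compounds

F1 | step 15 | [(1S,2S,4S,5S)-2-(3-bromobut-3-en-1-yl)-5-[(tert-butyldimethylsilyl)oxy]-4-(2-chloroethyl)-3,3-dimethylcyclohexyl]methanol | OC[C@H]1C[C@H](O[Si](C)(C)C(C)(C)C)[C@@H](CCCl)C(C)(C)[C@H]1CCC(Br)=C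
F2 | step 15 | tert-butyl{[(1S,2S,4S,5S)-4-(3-bromobut-3-en-1-yl)-2-(2-chloroethyl)-5-(iodomethyl)-3,3-dimethylcyclohexyl]oxy}dimethylsilane | IC[C@H]1C[C@H](O[Si](C)(C)C(C)(C)C)[C@@H](CCCl)C(C)(C)[C@H]1CCC(Br)=C
F3 | step 5 | (1R,2R,4S)-2-allyl-4-(3-bromobut-3-en-1-yl)-3,3-dimethyl-5-oxocyclohexyl acetate (acetate of ent-16) | O=C1C[C@@H](OC(C)=O)[C@H](CC=C)C(C)(C)[C@@H]1CCC(Br)=C
F4 | step 8 | (2S,4S,5S)-4-allyl-2-(3-bromobut-3-en-1-yl)-5-hydroxy-3,3-dimethylcyclohexan-1-one (C2 epimer of 16) | O=C1C[C@H](O)[C@@H](CC=C)C(C)(C)[C@@H]1CCC(Br)=C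
F5 | step 8 | (2S,4S,5S)-4-allyl-2-(3-bromobut-3-en-1-yl)-5-[(tert-butyldimethylsilyl)oxy]-3,3-dimethylcyclohexan-1-one (C2 epimer of 17) | O=C1C[C@H](O[Si](C)(C)C(C)(C)C)[C@@H](CC=C)C(C)(C)[C@@H]1CCC(Br)=C
F6 | step 25 | (2S,3S,5E)-1-[(tert-butyldimethylsilyl)oxy]-6-iodo-2-methylhept-5-en-3-yl methanesulfonate | I/C(C)=C/C[C@H](OS(C)(=O)=O)[C@@H](C)CO[Si](C)(C)C(C)(C)C
F7 | step 25 | tert-butyl{[(2S,3R,5E)-6-iodo-3-[(2-methoxypropan-2-yl)peroxy]-2-methylhept-5-en-1-yl]oxy}dimethylsilane | I/C(C)=C/C[C@@H](OOC(C)(C)OC)[C@@H](C)CO[Si](C)(C)C(C)(C)C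
F8 | step 26 | (6S,7S)-8-[(tert-butyldimethylsilyl)oxy]-1-[(2S,3S,4aS,8aR)-2-[(tert-butyldimethylsilyl)oxy]-4,4-dimethyl-7-oxodecahydronaphthalen-3-yl]-3,7-dimethyl-3-[(triethylsilyl)peroxy]octan-6-yl methanesulfonate (both C3 epimers of the octane chain, C6′ of the target) | O=C1CC[C@H]2[C@@H](C1)C[C@H](O[Si](C)(C)C(C)(C)C)[C@@H](CCC(C)(OO[Si](CC)(CC)CC)CC[C@H](OS(C)(=O)=O)[C@@H](C)CO[Si](C)(C)C(C)(C)C)C2(C)C
F9 | step 26 | (3′R,6′R) epimer of 41 (C6′ epimer) | O=C1CC[C@H]2[C@@H](C1)C[C@H](O[Si](C)(C)C(C)(C)C)[C@@H](CC[C@]3(C)CC[C@H]([C@@H](C)CO[Si](C)(C)C(C)(C)C)OO3)C2(C)C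
F10 | step 29 | (2R)-2-[(3R,6S)-6-{2-[(3S,4aS,8aS)-2,7-dihydroxy-4,4-dimethyl-2,7-bis[(trimethylsilyl)methyl]decahydronaphthalen-3-yl]ethyl}-6-methyl-1,2-dioxan-3-yl]propanoic acid (carbinol centres undefined) | C[Si](C)(C)CC1(O)CC[C@H]2[C@@H](C1)CC(O)(C[Si](C)(C)C)[C@@H](CC[C@@]3(C)CC[C@H]([C@@H](C)C(=O)O)OO3)C2(C)C
A1 | alternative 1 | 7-benzyloxy-2-(2-methylprop-1-enyl)bicyclo[2.2.2]oct-5-en-2-ol (alkenyl group syn to the alkene bridge, benzyloxy group syn to the alkene bridge) | O[C@]1(C=C(C)C)C[C@H]2C=C[C@@H]1[C@H](OCc1ccccc1)C2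
A2 | alternative 1 | cis-fused 7-benzyloxy-4,4-dimethyl-3,4,4a,7,8,8a-hexahydronaphthalen-2(1H)-one | C(c1ccccc1)O[C@H]1C=C[C@H]2[C@@H](C1)CC(=O)CC2(C)C
A3 | alternative 2 | meso cis-5,5-dimethyl-4,6-bis(3-oxobutyl)cyclohexane-1,3-dione | CC(=O)CC[C@H]1C(=O)CC(=O)[C@@H](CCC(C)=O)C1(C)C
A4 | alternative 2 | bicyclic enedione with a 3-oxobutyl arm on C3 | O=C1CC[C@H]2C(=C1)CC(=O)[C@@H](CCC(C)=O)C2(C)C
A5 | alternative 3 | cis-decalin-2,7-dione carrying the (3E,6R,7S)-8-silyloxy-6-hydroperoxy-3,7-dimethyloct-3-enyl chain on C3 | O=C1CC[C@H]2[C@@H](C1)CC(=O)[C@@H](CC/C(C)=C/C[C@@H](OO)[C@@H](C)CO[Si](C)(C)C(C)(C)C)C2(C)C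
A6 | alternative 3 | 1,2-dioxane on the cis-decalin-2,7-dione with a silyl-protected primary alcohol | O=C1CC[C@H]2[C@@H](C1)CC(=O)[C@@H](CC[C@@]1(C)CC[C@H]([C@@H](C)CO[Si](C)(C)C(C)(C)C)OO1)C2(C)C
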